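I kept my books on what stays behind: s, the fraction of left-handed and right-handed substrate together still unreacted.

| flask | left-handed substrate | right-handed substrate | partner | free catalyst | racemization catalyst | added ligand | remark | time |
|---|---|---|---|---|---|---|---|---|
| spring | 0.10 M | 0.10 M | 2.2 equiv (in portions, 3) | 0.034 mol% | 0.058 mol% | 0.12 mM | run made earlier; portions every 3.0 min |  |
| winter | 0.10 M | 0.10 M | 2.2 equiv (in portions, 3) | 0.14 mol% | 0.058 mol% | 0.12 mM | run made earlier; portions every 3.0 min |  |
| dusk | 0.10 M | 0.10 M | 4.4 equiv (in portions, 3) | 0.068 mol% | 0.058 mol% | 0.12 mM | run made earlier; portions every 3.0 min |  |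
| flask | 0.10 M | 0.10 M | 2.20 equiv (in portions, 3) | 0.068 mol% | 0.058 mol% | 0.12 mM | the portions of partner follow each other after 3.0 min, the first at the start | 50 min |

| run | time / min | left-handed substrate / % | right-handed product / % | left-handed product / % | right-handed substrate / % |
|---|---|---|---|---|---|
| spring | 4.00 | 49.0 | 0.7 | 0 | 49.8 |
| spring | 8.00 | 47.0 | 1.6 | 4.6 | 46.7 |
| spring | 12.0 | 44.8 | 3.9 | 9.2 | 44.1 |
| spring | 15.0 | 41.1 | 4.2 | 7.5 | 43.3 |
| spring | 20.0 | 39.8 | 8.1 | 13.6 | 40.6 |
| spring | 25.0 | 38.0 | 10.1 | 16.8 | 38.7 |
| spring | 30.0 | 36.2 | 9.6 | 18.6 | 35.2 |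
| winter | 2.50 | 45.9 | 3.2 | 3.6 | 46.7 |
| winter | 4.00 | 43.5 | 4.2 | 8.3 | 44.8 |
| winter | 6.00 | 38.9 | 6.5 | 11.4 | 40.9 |
| winter | 8.00 | 34.5 | 12.2 | 18.9 | 36.2 |
| winter | 12.0 | 26.9 | 14.7 | 27.6 | 30.8 |
| winter | 20.0 | 18.2 | 20.5 | 35.5 | 22.9 |
| winter | 30.0 | 13.4 | 25.4 | 44.1 | 14.6 |
| dusk | 2.50 | 48.1 | 1.8 | 3.7 | 49.4 |
| dusk | 5.00 | 41.5 | 4.8 | 9.4 | 43.0 |
| dusk | 8.00 | 35.8 | 10.0 | 16.8 | 38.0 |
| dusk | 15.0 | 25.5 | 18.4 | 30.9 | 26.3 |
| dusk | 30.0 | 11.3 | 27.4 | 48.2 | 13.8 |

(scatter of a reading: 1 percentage point)

- where most of what was charged as left-handed substrate and right-handed substrate together, at 50 min is found (right-handed product / left-handed product / left-handed substrate / right-handed substrate)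
- the largest share itself, whichever of these holds it, in percent of the left-handed substrate and right-handed substrate together charged

- free catalyst is single-handed; left-handed substrate and right-handed substrate are mirror images of each other, charged as a racemate, each of them at the stated concentration

The flask held β = 1.10 mol of partner per mole of that pair, so the pair was the limiting reagent, with a surplus of partner e = 0.100 mol per mole and partner left s + e. At 30.0 min the dusk run still held 11.3 % and 13.8 % of the two substrates, so I treated them as one pool, with ds/dt = −κs(s + e). Integration gave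

ln[(s + e)/(βs)] = eκτ,

where τ is the time counted from the mean addition of the portions, 3.00 min after the start.

The dusk run had the flask's catalyst and ligand charges and differed in partner. Its last reading left s = 25.1 %, which gave the pool constant κ = 0.0298 min⁻¹, the decay constant of the fraction left per unit of partner. Its 15.0 min reading gave 0.0285 min⁻¹, so I held κ constant. Its 30.0 min reading gave f = 63.8 %, the left-handed share of product.

My ledger for the flask at τ = 47.0 min:

Unreacted pair: s = e/(β exp(eκτ) − 1) = 37.7 %
Left-handed product: 39.7 %
Right-handed product: 22.6 %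
Partner left, of its charge: (s + e)/β = 43.3 %

So I placed most in left-handed product, ahead of either substrate at about 18.9 %.

The forecast, left-handed product at 42 % from “gives about 65% conversion at 50 min”, stood 2.3 percentage points above my entry.

The flask gave left-handed product at 39.9 %, with 22.3 % right-handed product, 18.2 % left-handed substrate and 19.6 % right-handed substrate.

    partner + free catalyst + left-handed substrate → free catalyst + left-handed product (k = 110 L² mol⁻² s⁻¹)
    partner + free catalyst + right-handed substrate → free catalyst + right-handed product (k = 59.1 L² mol⁻² s⁻¹)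
    left-handed substrate + racemization catalyst ⇌ right-handed substrate + racemization catalyst, rate k3*[racemization catalyst]*[left-handed substrate] forward; the back reaction follows from the equilibrium constant (k = 841 L mol⁻¹ s⁻¹)
    2 racemization catalyst → spent catalyst (k = 151 L mol⁻¹ s⁻¹)
    free catalyst + added ligand ⇌ idle complex, settled at all times (K = 16000 L mol⁻¹)

At 50.0 min in the flask, coupling consumed left-handed substrate at 0.34 of the forward rate of its racemization. The two substrates then stood 1.4 points apart, close to the single pool that κ counts. Read back from the flask's own unreacted pair, κ came to 0.0297 min⁻¹. In the neighbour charged with 0.880 equiv of partner, β fell to 0.440, making partner the limiting reagent, and the same κ gave s = 70.1 %; that neighbour ended with 70.1 % of the pair unreacted.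

Readings and results stem from a simulated flask with made-up constants; scatter was added.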